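**Retrosynthetic overview**

1. Feature: ring A (C4a, C5, C6, C7, C8, C8a) is a pentasubstituted phloroglucinol ring with three different oxygens (O1, the C5 methyl ether, the C7 hydroxyl) and C8 bonded to the stereogenic methine C5''. It is therefore built new from an alkyne that already sits on C5''.
2. Ring C goes last: the C2–C1' bond by rhodium-catalysed asymmetric arylation of a chromone (sets C2), and O1–C2 / C4–C4a from the ring A phenol by ortho-formylation, ethynylation, oxidation and 6-endo closure.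
3. Ring A: the C8–C8a and C6–C7 bonds are cut back to siloxyalkyne 21 and 3-methoxycyclobutenone 23 (benzannulation).
4. Siloxyalkyne 21: C5'' by catalytic asymmetric conjugate alkynylation of an aryl enone whose C7'' carbonyl then becomes the E-styrene; the enone by cross-metathesis; C3'' by allylboration. A late reduction of a C3'' ketone flanked by two methylene groups is avoided.
5. Order of ring formation: ring A (step 15), then ring C (step 18); ring B and the two heptanoid arenes are bought.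

Key step: step 15

Assumption: the catalyst enantiomers written in steps 9 and 19 are those expected to give Si-face alkynylation of C5'' and Re-face arylation of C2; if either induction proves opposite, the mirror-image diol or bisphosphine is used.

Notation: Ar = 4-(tert-butyldimethylsilyloxy)phenyl; TBS = tert-butyldimethylsilyl; TIPS = triisopropylsilyl; C1''–C7'' are the heptanoid carbons (aryl groups on C1'' and C7'', oxygen on C3'', branch at C5''); Hep = (1E,3S,5S)-5-(TBSO)-1,7-bis(Ar)hept-1-en-3-yl, the protected heptanoid bonded through C5''.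

**Route**

Step 1
Reactants: 1 methyl 3-(4-hydroxyphenyl)propanoate
Product: 2 methyl 3-[4-(tert-butyldimethylsilyloxy)phenyl]propanoate
Conditions: TBSCl, imidazole, DMF, rt
Reagents that add atoms: tert-butyldimethylsilyl chloride, CC(C)(C)[Si](C)(C)Cl
Why: Imidazole-promoted silylation of a phenol is routine and leaves the methyl ester untouched.

Step 2
Reactants: 2 methyl 3-[4-(tert-butyldimethylsilyloxy)phenyl]propanoate
Product: 3 3-[4-(tert-butyldimethylsilyloxy)phenyl]propanal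
Conditions: i-Bu2AlH (1.05 equiv), CH2Cl2, −78 °C; Rochelle salt work-up
Reagents that add atoms: none
Why: Partial ester reduction; the aluminium hemiacetal is stable at −78 °C and releases the aldehyde only on work-up, and the aryl silyl ether is inert.

Step 3
Reactants: 3 3-[4-(tert-butyldimethylsilyloxy)phenyl]propanal
Product: 5 (S)-1-[4-(tert-butyldimethylsilyloxy)phenyl]hex-5-en-3-ol, via homoallyl diisopinocampheylborinate 4 (not isolated)
Conditions: (+)-Ipc2B(allyl) (from (−)-α-pinene, 1.2 equiv), Et2O, −78 °C; then aq NaOAc, 30% H2O2, rt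
Reagents that add atoms: (+)-B-allyldiisopinocampheylborane, C=CCB([C@H]1C[C@H]2C[C@@H]([C@@H]1C)C2(C)C)[C@H]1C[C@H]2C[C@@H]([C@@H]1C)C2(C)C
Why: Brown allylboration through a closed chair transition state; this reagent adds allyl to the Re face of an unbranched aldehyde, which sets C3'' as S, and the buffered peroxide work-up spares the aryl silyl ether.

Step 4
Reactants: 5 (S)-1-[4-(tert-butyldimethylsilyloxy)phenyl]hex-5-en-3-ol
Product: 6 (S)-3-(TBSO)-1-(Ar)hex-5-ene
Conditions: TBSCl, imidazole, DMF, rt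
Reagents that add atoms: tert-butyldimethylsilyl chloride, CC(C)(C)[Si](C)(C)Cl
Why: Standard silylation of a secondary alcohol; the ether carries C3''–O through the organometallic, oxidative and thermal steps that follow.

Step 5
Reactants: 7 4-(tert-butyldimethylsilyloxy)benzaldehyde
Product: 8 1-(Ar)prop-2-en-1-ol (racemic)
Conditions: CH2=CHMgBr, THF, −78 → 0 °C
Reagents that add atoms: vinylmagnesium bromide, C=C[Mg]Br
Why: Grignard 1,2-addition to a non-enolisable aldehyde; the carbinol centre is removed in the next step.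

Step 6
Reactants: 8 1-(Ar)prop-2-en-1-ol
Product: 9 1-(Ar)prop-2-en-1-one
Conditions: MnO2 (activated, excess), CH2Cl2, rt; used at once
Reagents that add atoms: none
Why: MnO2 oxidises the benzylic and allylic alcohol selectively under neutral conditions; the aryl vinyl ketone is not stored because it polymerises.

Step 7
Reactants: 6 (S)-3-(TBSO)-1-(Ar)hex-5-ene; 9 1-(Ar)prop-2-en-1-one
Product: 10 (S,E)-5-(TBSO)-1,7-bis(Ar)hept-2-en-1-one
Conditions: second-generation Hoveyda–Grubbs catalyst (5 mol %), 9 (3 equiv), CH2Cl2, 40 °C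
Reagents that add atoms: none
Why: Olefin cross-metathesis between a terminal alkene and an electron-poor vinyl ketone that does not homodimerise is selective for the cross product and gives the E-enone.

Step 8
Reactants: 11 ethynyltrimethylsilane
Product: 14 diisopropyl [(trimethylsilyl)ethynyl]boronate, via lithium (trimethylsilyl)acetylide 12 (not isolated), via lithium alkynyl(triisopropoxy)borate 13 (not isolated)
Conditions: n-BuLi, Et2O, −78 °C; B(Oi-Pr)3, −78 °C; anhydrous HCl in Et2O, −78 °C → rt; filtration, distillation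
Reagents that add atoms: triisopropyl borate, CC(C)OB(OC(C)C)OC(C)C
Why: Standard preparation of a 1-alkynyl boronic ester: acetylide borylation gives the ate complex, and anhydrous protonolysis removes one isopropoxide.

Step 9
Reactants: 10 (S,E)-5-(TBSO)-1,7-bis(Ar)hept-2-en-1-one; 14 diisopropyl [(trimethylsilyl)ethynyl]boronate
Product: 15 (3S,5S)-5-(TBSO)-1,7-bis(Ar)-3-[(trimethylsilyl)ethynyl]heptan-1-one
Conditions: (R)-3,3'-diiodo-1,1'-bi-2-naphthol (20 mol %), 14 (3 equiv), CH2Cl2, rt → 40 °C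
Reagents that add atoms: none
Why: Binaphthol-catalysed asymmetric conjugate alkynylboration: ligand exchange gives a Lewis-acidic binaphthol alkynylboronate that binds the s-cis enone carbonyl and delivers the alkynyl group through a closed six-membered transition state, so addition is strictly 1,4 and the catalyst, not the remote C3'' centre, selects the Si face of C5'' (5''S).

Step 10
Reactants: 15 (3S,5S)-5-(TBSO)-1,7-bis(Ar)-3-[(trimethylsilyl)ethynyl]heptan-1-one
Product: 16 (3R,5S)-5-(TBSO)-1,7-bis(Ar)-3-[(trimethylsilyl)ethynyl]heptan-1-ol (both C1 epimers; C3 is unchanged in space and only its descriptor changes)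
Conditions: NaBH4, THF/MeOH (4:1), 0 °C
Reagents that add atoms: none
Why: Borohydride 1,2-reduction of the aryl ketone; the new carbinol centre is destroyed in the next step, so its configuration does not matter.

Step 11
Reactants: 16 (3R,5S)-5-(TBSO)-1,7-bis(Ar)-3-[(trimethylsilyl)ethynyl]heptan-1-ol
Product: 17 (3S,5S,6E)-3-(TBSO)-1,7-bis(Ar)-5-[(trimethylsilyl)ethynyl]hept-6-ene
Conditions: Burgess reagent (2 equiv), toluene, 50 °C
Reagents that add atoms: none
Why: Burgess dehydration (syn elimination of the sulfamate ester) of the electron-rich benzylic alcohol can only give the conjugated C6''=C7'' alkene, E from the favoured conformer, under neutral conditions that do not isomerise the skipped enyne at C5''.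

Step 12
Reactants: 17 (3S,5S,6E)-3-(TBSO)-1,7-bis(Ar)-5-[(trimethylsilyl)ethynyl]hept-6-ene
Product: 18 (3S,5S,6E)-3-(TBSO)-1,7-bis(Ar)-5-ethynylhept-6-ene
Conditions: AgNO3 (0.2 equiv), acetone/H2O (4:1), rt, dark
Reagents that add atoms: none
Why: Silver-catalysed protodesilylation cleaves only the alkynyl C–Si bond (through a silver acetylide) and leaves aryl and alkyl silyl ethers intact, which K2CO3/MeOH or fluoride would not.

Step 13
Reactants: 18 (3S,5S,6E)-3-(TBSO)-1,7-bis(Ar)-5-ethynylhept-6-ene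
Product: 21 (3S,5S,6E)-3-(TBSO)-1,7-bis(Ar)-5-[(triisopropylsilyloxy)ethynyl]hept-6-ene, via lithium acetylide 19 (not isolated), via lithium ynolate 20 (not isolated)
Conditions: LiN(SiMe3)2 (1.1 equiv), THF, −78 °C; t-BuOOLi (from t-BuOOH and LiN(SiMe3)2, 1.2 equiv), −78 → 0 °C; i-Pr3SiOTf (1.3 equiv), −78 °C → rt; Et3N-deactivated silica
Reagents that add atoms: tert-butyl hydroperoxide (as its lithium salt), CC(C)(C)OO; triisopropylsilyl triflate, CC(C)[Si](C(C)C)(C(C)C)OS(=O)(=O)C(F)(F)F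
Why: Electrophilic oxygen transfer from lithium tert-butyl peroxide to the lithium acetylide gives the ynolate, which the bulky silyl triflate captures on oxygen as a 1-siloxy-1-alkyne; the amide base removes only the alkyne C–H and leaves the C5'' hydrogen in place.

Step 14
Reactants: 22 cyclobutane-1,3-dione
Product: 23 3-methoxycyclobut-2-en-1-one
Conditions: Me3SiCHN2, MeOH/CH2Cl2, 0 °C
Reagents that add atoms: (trimethylsilyl)diazomethane, C[Si](C)(C)C=[N+]=[N-]
Why: O-Methylation of the strongly acidic enol form (3-hydroxycyclobutenone) with a diazomethane surrogate gives the vinylogous ester.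

Step 15
Reactants: 21 (3S,5S,6E)-3-(TBSO)-1,7-bis(Ar)-5-[(triisopropylsilyloxy)ethynyl]hept-6-ene; 23 3-methoxycyclobut-2-en-1-one
Product: 28 2-(Hep)-5-methoxy-3-(triisopropylsilyloxy)phenol, via methoxyvinylketene 24 (not isolated), via vinylcyclobutenone adduct 25 (not isolated), via dienylketene 26 (not isolated), via cyclohexadienone 27 (not isolated)
Conditions: 23 (1.5 equiv), toluene, 80 → 110 °C, argon
Reagents that add atoms: none
Why: Danheiser benzannulation: on heating, 23 undergoes 4π electrocyclic opening to methoxyvinylketene 24, whose carbonyl carbon is attacked by the nucleophilic alkyne carbon that bears C5'' in a regioselective [2+2] cycloaddition, forming the C8–C8a and C6–C7 bonds of adduct 25. A second 4π opening gives dienylketene 26, and ring A is closed by thermal 6π electrocyclization to dienone 27, which tautomerises to phenol 28. The closest known reaction type is the aromatic annulation of cyclobutenones with trialkylsilyloxyalkynes, which gives resorcinol monosilyl ethers with this orientation. No stereocentre is formed; C5'' and C3'' are spectators under neutral heating, and the isolated styrene does not intercept the ketene. The selectivity needed is the orientation of the ketene–alkyne cycloaddition, which the oxygen polarisation of the siloxyalkyne secures. The chain therefore ends up between a free hydroxyl (future O1) and the silyl ether (future O7), para to the methoxy group, so no choice between C6 and C8 or between O1 and O7 has to be made.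

Step 16
Reactants: 28 2-(Hep)-5-methoxy-3-(triisopropylsilyloxy)phenol
Product: 30 3-(Hep)-2-hydroxy-6-methoxy-4-(triisopropylsilyloxy)benzaldehyde, via hydroxymethylphenol 29 (not isolated)
Conditions: MgCl2 (3 equiv), Et3N (6 equiv), (CH2O)n (8 equiv), MeCN, 75 °C
Reagents that add atoms: paraformaldehyde (as formaldehyde), C=O
Why: Magnesium-mediated ortho-formylation (Casnati–Skattebøl): the magnesium phenoxide delivers formaldehyde to its only free ortho position (C4a) and a second formaldehyde oxidises the hydroxymethyl intermediate by hydride transfer, so the position between the silyl ether and the methoxy group is not touched and no acid is used.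

Step 17
Reactants: 30 3-(Hep)-2-hydroxy-6-methoxy-4-(triisopropylsilyloxy)benzaldehyde
Product: 31 1-[3-(Hep)-2-hydroxy-6-methoxy-4-(triisopropylsilyloxy)phenyl]prop-2-yn-1-ol (both carbinol epimers)
Conditions: HC≡CMgBr (4 equiv), THF, 0 °C → rt; pH 7 work-up; used crude
Reagents that add atoms: ethynylmagnesium bromide, C#C[Mg]Br
Why: Grignard addition to the salicylaldehyde after deprotonation of the phenol by the first equivalent; the carbinol is oxidised next, so its configuration is irrelevant, and it is not purified because ortho-hydroxybenzylic alcohols ionise easily.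

Step 18
Reactants: 31 1-[3-(Hep)-2-hydroxy-6-methoxy-4-(triisopropylsilyloxy)phenyl]prop-2-yn-1-ol
Product: 33 8-(Hep)-5-methoxy-7-(triisopropylsilyloxy)-4H-chromen-4-one, via ethynyl ketone 32 (not isolated)
Conditions: MnO2 (excess), CH2Cl2, rt; filter; K2CO3 (0.5 equiv), acetone, rt
Reagents that add atoms: none
Why: MnO2 oxidises the propargylic and benzylic alcohol to the 2-hydroxyaryl ethynyl ketone, whose phenoxide adds 6-endo-dig (oxa-Michael) to the unsubstituted alkyne terminus and closes ring C as the chromone.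

Step 19
Reactants: 33 8-(Hep)-5-methoxy-7-(triisopropylsilyloxy)-4H-chromen-4-one; 34 4-(tert-butyldimethylsilyloxy)phenylboronic acid
Product: 35 (2S)-2-(Ar)-8-(Hep)-5-methoxy-7-(triisopropylsilyloxy)chroman-4-one
Conditions: 34 (3 equiv), [Rh(OH)(cod)]2 (3 mol %), (S)-MeO-F12-BIPHEP (7 mol %), toluene/H2O (10:1), 30 °C
Reagents that add atoms: none
Why: Rhodium-catalysed asymmetric 1,4-addition of an arylboronic acid to a chromone (Hayashi–Miyaura type): the aryl–rhodium species inserts the C2=C3 bond and hydrolysis of the oxa-π-allyl releases the flavanone; the electron-poor chiral bisphosphine directs the aryl group to the Re face of C2 (2S), and base-free conditions prevent ring opening of the product.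

Step 20
Reactants: 35 (2S)-2-(Ar)-8-(Hep)-5-methoxy-7-(triisopropylsilyloxy)chroman-4-one
Product: 36 (2S)-7-hydroxy-8-[(1E,3S,5S)-5-hydroxy-1,7-bis(4-hydroxyphenyl)hept-1-en-3-yl]-2-(4-hydroxyphenyl)-5-methoxychroman-4-one (CNP0191649.2)
Conditions: Bu4NF/AcOH (1:1, 8 equiv), THF, 0 °C → rt; pH 7 buffer work-up
Reagents that add atoms: none
Why: Fluoride cleaves the four aryl silyl ethers and the secondary alkyl silyl ether, while the acetic acid buffer keeps the phenols protonated so that the flavanone does not open by retro-oxa-Michael reaction (which would racemise C2) and no strong acid is present to add the C7 phenol across the styrene.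

**Compound list**

1 | methyl 3-(4-hydroxyphenyl)propanoate | COC(=O)CCc1ccc(O)cc1 | starting material
2 | methyl 3-[4-(tert-butyldimethylsilyloxy)phenyl]propanoate | COC(=O)CCc1ccc(O[Si](C)(C)C(C)(C)C)cc1 | intermediate
3 | 3-[4-(tert-butyldimethylsilyloxy)phenyl]propanal | O=CCCc1ccc(O[Si](C)(C)C(C)(C)C)cc1 | intermediate
4 | (S)-1-(Ar)hex-5-en-3-yl diisopinocampheylborinate | C=CC[C@H](CCc1ccc(O[Si](C)(C)C(C)(C)C)cc1)OB([C@H]1C[C@H]2C[C@@H]([C@@H]1C)C2(C)C)[C@H]1C[C@H]2C[C@@H]([C@@H]1C)C2(C)C | intermediate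
5 | (S)-1-[4-(tert-butyldimethylsilyloxy)phenyl]hex-5-en-3-ol | C=CC[C@@H](O)CCc1ccc(O[Si](C)(C)C(C)(C)C)cc1 | intermediate
6 | (S)-3-(TBSO)-1-(Ar)hex-5-ene | C=CC[C@@H](O[Si](C)(C)C(C)(C)C)CCc1ccc(O[Si](C)(C)C(C)(C)C)cc1 | intermediate
7 | 4-(tert-butyldimethylsilyloxy)benzaldehyde | O=Cc1ccc(O[Si](C)(C)C(C)(C)C)cc1 | starting material
8 | 1-(Ar)prop-2-en-1-ol (racemic) | C=CC(O)c1ccc(O[Si](C)(C)C(C)(C)C)cc1 | intermediate
9 | 1-(Ar)prop-2-en-1-one | C=CC(=O)c1ccc(O[Si](C)(C)C(C)(C)C)cc1 | intermediate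
10 | (S,E)-5-(TBSO)-1,7-bis(Ar)hept-2-en-1-one | O=C(/C=C/C[C@@H](O[Si](C)(C)C(C)(C)C)CCc1ccc(O[Si](C)(C)C(C)(C)C)cc1)c1ccc(O[Si](C)(C)C(C)(C)C)cc1 | intermediate
11 | ethynyltrimethylsilane | C#C[Si](C)(C)C | starting material
12 | lithium (trimethylsilyl)acetylide | [Li]C#C[Si](C)(C)C | intermediate
13 | lithium triisopropoxy[(trimethylsilyl)ethynyl]borate | [Li+].CC(C)O[B-](OC(C)C)(OC(C)C)C#C[Si](C)(C)C | intermediate
14 | diisopropyl [(trimethylsilyl)ethynyl]boronate | CC(C)OB(OC(C)C)C#C[Si](C)(C)C | intermediate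
15 | (3S,5S)-5-(TBSO)-1,7-bis(Ar)-3-[(trimethylsilyl)ethynyl]heptan-1-one | O=C(C[C@@H](C#C[Si](C)(C)C)C[C@@H](O[Si](C)(C)C(C)(C)C)CCc1ccc(O[Si](C)(C)C(C)(C)C)cc1)c1ccc(O[Si](C)(C)C(C)(C)C)cc1 | intermediate
16 | (3R,5S)-5-(TBSO)-1,7-bis(Ar)-3-[(trimethylsilyl)ethynyl]heptan-1-ol, both C1 epimers | OC(C[C@@H](C#C[Si](C)(C)C)C[C@@H](O[Si](C)(C)C(C)(C)C)CCc1ccc(O[Si](C)(C)C(C)(C)C)cc1)c1ccc(O[Si](C)(C)C(C)(C)C)cc1 | intermediate
17 | (3S,5S,6E)-3-(TBSO)-1,7-bis(Ar)-5-[(trimethylsilyl)ethynyl]hept-6-ene | C[Si](C)(C)C#C[C@H](/C=C/c1ccc(O[Si](C)(C)C(C)(C)C)cc1)C[C@@H](O[Si](C)(C)C(C)(C)C)CCc1ccc(O[Si](C)(C)C(C)(C)C)cc1 | intermediate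
18 | (3S,5S,6E)-3-(TBSO)-1,7-bis(Ar)-5-ethynylhept-6-ene | C#C[C@H](/C=C/c1ccc(O[Si](C)(C)C(C)(C)C)cc1)C[C@@H](O[Si](C)(C)C(C)(C)C)CCc1ccc(O[Si](C)(C)C(C)(C)C)cc1 | intermediate
19 | lithium acetylide of 18 | [Li]C#C[C@H](/C=C/c1ccc(O[Si](C)(C)C(C)(C)C)cc1)C[C@@H](O[Si](C)(C)C(C)(C)C)CCc1ccc(O[Si](C)(C)C(C)(C)C)cc1 | intermediate
20 | lithium ynolate from 19 | [Li]OC#C[C@H](/C=C/c1ccc(O[Si](C)(C)C(C)(C)C)cc1)C[C@@H](O[Si](C)(C)C(C)(C)C)CCc1ccc(O[Si](C)(C)C(C)(C)C)cc1 | intermediate
21 | (3S,5S,6E)-3-(TBSO)-1,7-bis(Ar)-5-[(triisopropylsilyloxy)ethynyl]hept-6-ene | CC(C)[Si](C(C)C)(C(C)C)OC#C[C@H](/C=C/c1ccc(O[Si](C)(C)C(C)(C)C)cc1)C[C@@H](O[Si](C)(C)C(C)(C)C)CCc1ccc(O[Si](C)(C)C(C)(C)C)cc1 | intermediate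
22 | cyclobutane-1,3-dione | O=C1CC(=O)C1 | starting material
23 | 3-methoxycyclobut-2-en-1-one | COC1=CC(=O)C1 | intermediate
24 | 3-methoxybuta-1,3-dien-1-one (methoxyvinylketene) | C=C(OC)C=C=O | intermediate
25 | 2-(Hep)-4-(1-methoxyethenyl)-3-(triisopropylsilyloxy)cyclobut-2-en-1-one, both C4 epimers | C=C(OC)C1C(O[Si](C(C)C)(C(C)C)C(C)C)=C([C@H](/C=C/c2ccc(O[Si](C)(C)C(C)(C)C)cc2)C[C@@H](O[Si](C)(C)C(C)(C)C)CCc2ccc(O[Si](C)(C)C(C)(C)C)cc2)C1=O | intermediate
26 | (3E)-2-(Hep)-5-methoxy-3-(triisopropylsilyloxy)hexa-1,3,5-trien-1-one (dienylketene) | O=C=C([C@H](/C=C/c1ccc(O[Si](C)(C)C(C)(C)C)cc1)C[C@@H](O[Si](C)(C)C(C)(C)C)CCc1ccc(O[Si](C)(C)C(C)(C)C)cc1)/C(O[Si](C(C)C)(C(C)C)C(C)C)=C\C(OC)=C | intermediate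
27 | 2-(Hep)-5-methoxy-3-(triisopropylsilyloxy)cyclohexa-2,4-dien-1-one | O=C1CC(OC)=CC(O[Si](C(C)C)(C(C)C)C(C)C)=C1[C@H](/C=C/c1ccc(O[Si](C)(C)C(C)(C)C)cc1)C[C@@H](O[Si](C)(C)C(C)(C)C)CCc1ccc(O[Si](C)(C)C(C)(C)C)cc1 | intermediate
28 | 2-(Hep)-5-methoxy-3-(triisopropylsilyloxy)phenol | COc1cc(O)c([C@H](/C=C/c2ccc(O[Si](C)(C)C(C)(C)C)cc2)C[C@@H](O[Si](C)(C)C(C)(C)C)CCc2ccc(O[Si](C)(C)C(C)(C)C)cc2)c(O[Si](C(C)C)(C(C)C)C(C)C)c1 | intermediate
29 | 2-(Hep)-6-(hydroxymethyl)-5-methoxy-3-(triisopropylsilyloxy)phenol | COc1cc(O[Si](C(C)C)(C(C)C)C(C)C)c([C@H](/C=C/c2ccc(O[Si](C)(C)C(C)(C)C)cc2)C[C@@H](O[Si](C)(C)C(C)(C)C)CCc2ccc(O[Si](C)(C)C(C)(C)C)cc2)c(O)c1CO | intermediate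
30 | 3-(Hep)-2-hydroxy-6-methoxy-4-(triisopropylsilyloxy)benzaldehyde | COc1cc(O[Si](C(C)C)(C(C)C)C(C)C)c([C@H](/C=C/c2ccc(O[Si](C)(C)C(C)(C)C)cc2)C[C@@H](O[Si](C)(C)C(C)(C)C)CCc2ccc(O[Si](C)(C)C(C)(C)C)cc2)c(O)c1C=O | intermediate
31 | 1-[3-(Hep)-2-hydroxy-6-methoxy-4-(triisopropylsilyloxy)phenyl]prop-2-yn-1-ol, both carbinol epimers | COc1cc(O[Si](C(C)C)(C(C)C)C(C)C)c([C@H](/C=C/c2ccc(O[Si](C)(C)C(C)(C)C)cc2)C[C@@H](O[Si](C)(C)C(C)(C)C)CCc2ccc(O[Si](C)(C)C(C)(C)C)cc2)c(O)c1C(O)C#C | intermediate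
32 | 1-[3-(Hep)-2-hydroxy-6-methoxy-4-(triisopropylsilyloxy)phenyl]prop-2-yn-1-one | COc1cc(O[Si](C(C)C)(C(C)C)C(C)C)c([C@H](/C=C/c2ccc(O[Si](C)(C)C(C)(C)C)cc2)C[C@@H](O[Si](C)(C)C(C)(C)C)CCc2ccc(O[Si](C)(C)C(C)(C)C)cc2)c(O)c1C(=O)C#C | intermediate
33 | 8-(Hep)-5-methoxy-7-(triisopropylsilyloxy)-4H-chromen-4-one | COc1cc(O[Si](C(C)C)(C(C)C)C(C)C)c([C@H](/C=C/c2ccc(O[Si](C)(C)C(C)(C)C)cc2)C[C@@H](O[Si](C)(C)C(C)(C)C)CCc2ccc(O[Si](C)(C)C(C)(C)C)cc2)c2OC=CC(=O)c12 | intermediate
34 | 4-(tert-butyldimethylsilyloxy)phenylboronic acid | OB(O)c1ccc(O[Si](C)(C)C(C)(C)C)cc1 | starting material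
35 | (2S)-2-(Ar)-8-(Hep)-5-methoxy-7-(triisopropylsilyloxy)chroman-4-one | COc1cc(O[Si](C(C)C)(C(C)C)C(C)C)c([C@H](/C=C/c2ccc(O[Si](C)(C)C(C)(C)C)cc2)C[C@@H](O[Si](C)(C)C(C)(C)C)CCc2ccc(O[Si](C)(C)C(C)(C)C)cc2)c2c1C(=O)C[C@@H](c1ccc(O[Si](C)(C)C(C)(C)C)cc1)O2 | intermediate
36 | (2S)-7-hydroxy-8-[(1E,3S,5S)-5-hydroxy-1,7-bis(4-hydroxyphenyl)hept-1-en-3-yl]-2-(4-hydroxyphenyl)-5-methoxychroman-4-one | COc1cc(O)c([C@H](/C=C/c2ccc(O)cc2)C[C@@H](O)CCc2ccc(O)cc2)c2c1C(=O)C[C@@H](c1ccc(O)cc1)O2 | target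

**Step count and risk**

Total: 20 steps. Longest linear sequence: 16 steps (1 → 2 → 3 → 5 → 6 → 10 → 15 → 16 → 17 → 18 → 21 → 28 → 30 → 31 → 33 → 35 → 36).

Steps most likely to fail:

Step 15 (benzannulation). The siloxyalkyne may be lost to ketene oligomerisation or thermal decay before the cyclobutenone has opened, or the cascade may stall at the cyclobutenone adduct. The fallback sets out from 21 and comes back at 28. The vinylketene 24 is generated at 0–25 °C instead, by 1,4-dehydrochlorination of (E)-3-methoxybut-2-enoyl chloride F1 (from the purchased acid and oxalyl chloride) with Et3N in CH2Cl2 in the presence of 21. The ketene–siloxyalkyne [2+2] adduct 25 is then isolated and heated on its own in toluene (80–110 °C), where the second ring opening and the 6π closure give 28.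

Step 9 (conjugate alkynylation). Alkynyl transfer from the silylethynyl boronate may be slow, or facial selectivity may be eroded by a mismatch with C3''. The fallback sets out from 10 and comes back at 18. Rhodium-catalysed conjugate addition of (triisopropylsilyl)acetylene ([Rh(OAc)(C2H4)2]2, (R)-DTBM-segphos, 1,4-dioxane, 80 °C; the bulky silyl group suppresses alkyne dimerisation) gives (3S,5S)-5-(TBSO)-1,7-bis(Ar)-3-[(triisopropylsilyl)ethynyl]heptan-1-one F2. NaBH4 reduction gives the heptan-1-ol F3, and Burgess dehydration gives (3S,5S,6E)-3-(TBSO)-1,7-bis(Ar)-5-[(triisopropylsilyl)ethynyl]hept-6-ene F4. Because the C-silyl group needs fluoride, Bu4NF removes all silyl groups to give (3S,5S,6E)-5-ethynyl-1,7-bis(4-hydroxyphenyl)hept-6-en-3-ol F5, and TBSCl/imidazole re-silylates the three hydroxyls to give 18.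

Step 19 (asymmetric arylation). Insertion into the electron-rich, peri-substituted chromone may be sluggish, with protodeboronation or ring opening of the flavanone competing, or face selection may be incomplete. The fallback sets out from 30 and comes back at 35. Takai iodo-olefination of 7 (CHI3, CrCl2, THF) gives (E)-1-(Ar)-2-iodoethene F6. Iodine–lithium exchange (t-BuLi, −78 °C) and addition to 30 gives (E)-1-[3-(Hep)-2-hydroxy-6-methoxy-4-(triisopropylsilyloxy)phenyl]-3-(Ar)prop-2-en-1-ol F7, and MnO2 oxidation gives the 2'-hydroxychalcone (E)-1-[3-(Hep)-2-hydroxy-6-methoxy-4-(triisopropylsilyloxy)phenyl]-3-(Ar)prop-2-en-1-one F8. A cinchona-derived bifunctional thiourea then catalyses the intramolecular oxa-Michael addition (phenol oxygen to the Si face of C2) to close ring C as 35; the minor C2 epimer is removed by chromatography.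

**Further compounds**

F1 | step 15 | (E)-3-methoxybut-2-enoyl chloride | CO/C(C)=C/C(=O)Cl
F2 | step 9 | (3S,5S)-5-(TBSO)-1,7-bis(Ar)-3-[(triisopropylsilyl)ethynyl]heptan-1-one | O=C(C[C@@H](C#C[Si](C(C)C)(C(C)C)C(C)C)C[C@@H](O[Si](C)(C)C(C)(C)C)CCc1ccc(O[Si](C)(C)C(C)(C)C)cc1)c1ccc(O[Si](C)(C)C(C)(C)C)cc1
F3 | step 9 | 5-(TBSO)-1,7-bis(Ar)-3-[(triisopropylsilyl)ethynyl]heptan-1-ol, both C1 epimers | OC(C[C@@H](C#C[Si](C(C)C)(C(C)C)C(C)C)C[C@@H](O[Si](C)(C)C(C)(C)C)CCc1ccc(O[Si](C)(C)C(C)(C)C)cc1)c1ccc(O[Si](C)(C)C(C)(C)C)cc1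
F4 | step 9 | (3S,5S,6E)-3-(TBSO)-1,7-bis(Ar)-5-[(triisopropylsilyl)ethynyl]hept-6-ene | CC(C)[Si](C(C)C)(C(C)C)C#C[C@H](/C=C/c1ccc(O[Si](C)(C)C(C)(C)C)cc1)C[C@@H](O[Si](C)(C)C(C)(C)C)CCc1ccc(O[Si](C)(C)C(C)(C)C)cc1
F5 | step 9 | (3S,5S,6E)-5-ethynyl-1,7-bis(4-hydroxyphenyl)hept-6-en-3-ol | C#C[C@H](/C=C/c1ccc(O)cc1)C[C@@H](O)CCc1ccc(O)cc1
F6 | step 19 | (E)-1-(Ar)-2-iodoethene | I/C=C/c1ccc(O[Si](C)(C)C(C)(C)C)cc1
F7 | step 19 | (E)-1-[3-(Hep)-2-hydroxy-6-methoxy-4-(triisopropylsilyloxy)phenyl]-3-(Ar)prop-2-en-1-ol, both carbinol epimers | COc1cc(O[Si](C(C)C)(C(C)C)C(C)C)c([C@H](/C=C/c2ccc(O[Si](C)(C)C(C)(C)C)cc2)C[C@@H](O[Si](C)(C)C(C)(C)C)CCc2ccc(O[Si](C)(C)C(C)(C)C)cc2)c(O)c1C(O)/C=C/c1ccc(O[Si](C)(C)C(C)(C)C)cc1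
F8 | step 19 | (E)-1-[3-(Hep)-2-hydroxy-6-methoxy-4-(triisopropylsilyloxy)phenyl]-3-(Ar)prop-2-en-1-one | COc1cc(O[Si](C(C)C)(C(C)C)C(C)C)c([C@H](/C=C/c2ccc(O[Si](C)(C)C(C)(C)C)cc2)C[C@@H](O[Si](C)(C)C(C)(C)C)CCc2ccc(O[Si](C)(C)C(C)(C)C)cc2)c(O)c1C(=O)/C=C/c1ccc(O[Si](C)(C)C(C)(C)C)cc1
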